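Labels: the upper flavan has rings A (benzo), B (2-aryl) and C (pyran), with atoms marked u. The lower epiafzelechin has rings D (benzo), E (2-aryl) and F (pyran), with plain flavan numbers.
Cuts: first the five O-benzyl groups and the C3–H bond (a flavan-3-one). Then ring F is cut at C4–C3 and O1–C8a together, giving a ring-D dielectrophile (C4–Cl, C8a–F) and a C3/O1 dinucleophile (dithiane carbanion plus C2 oxide). Last come C4–C4a, C4u–C6 and C2u–ring B.
Enabling feature: C8a of ring D is meta to O5 and O7, ortho to the C4a–CH2 arm and para to C6. A fluorine there is displaceable, pairs with C4 as a 1,3-dielectrophile, and leaves the ring-D precursor mirror-symmetric, so only the 4u-6 isomer can form. C3, a carbinol carbon beside C2–O, can be carried as a dithiane acyl anion.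
Forward order: ring B is added to 7-benzyloxychromone (ring C complete), ring D is joined at C4u, C4 is placed on ring D beside fluorine, and ring F is closed last in one flask.
Stereochemistry: C2u comes from ligand-controlled Pd conjugate addition. C4u comes from hydride capture of the C4u cation trans to ring B (2,4-cis). C2 comes from CBS reduction and is retained. C3 comes from bulky hydride attack on the 3-ketone anti to ring E (2,3-cis).

Key step: step 11

Assumption 1: the PyOx ligand is taken to induce the same facial sense on chromones as on 3-substituted cyclohexenones, which makes the (R)-ligand the one for 2S; otherwise its antipode is used.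
Assumption 2: in the CBS reduction of the aroyl dithiane 18, one calibration run is taken to settle which Me-CBS enantiomer is the catalyst for the R alcohol.

Step 1
Reactants: 1 7-hydroxy-4H-chromen-4-one
Product: 2 7-(benzyloxy)-4H-chromen-4-one
Conditions: BnBr, K2CO3, DMF, 25 °C
Reagents that add atoms: benzyl bromide BrCc1ccccc1
Why: Williamson ether synthesis on the acidic 7-phenol, which K2CO3 deprotonates without opening the pyranone ring; no stereocentre is formed.

Step 2
Reactants: 2 7-(benzyloxy)-4H-chromen-4-one; 3 [4-(benzyloxy)phenyl]boronic acid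
Product: 4 (2S)-7-(benzyloxy)-2-[4-(benzyloxy)phenyl]chroman-4-one
Conditions: Pd(OCOCF3)2 (5 mol %), (R)-t-BuPyOx (6 mol %), NH4PF6, H2O, ClCH2CH2Cl, 60 °C
Reagents that add atoms: none
Why: Pd-catalysed asymmetric conjugate addition of an arylboronic acid to a chromone, in which the aryl-palladium species held by the chiral pyridine-oxazoline inserts one enone face and so sets C2u as S, while the near-neutral medium avoids retro-oxa-Michael racemisation.

Step 3
Reactants: 5 5-fluorobenzene-1,3-diol
Product: 6 5-fluoro-2-iodobenzene-1,3-diol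
Conditions: I2, NaHCO3, H2O, 0 to 25 °C
Reagents that add atoms: iodine II
Why: Electrophilic aromatic iodination of a resorcinol under bicarbonate buffering, conditions known to place iodine between the two hydroxyls, a site that here is also para to fluorine whereas the alternatives are ortho to it.

Step 4
Reactants: 6 5-fluoro-2-iodobenzene-1,3-diol
Product: 7 1,3-bis(benzyloxy)-5-fluoro-2-iodobenzene
Conditions: BnBr (2.2 equiv), K2CO3, DMF, 25 °C
Reagents that add atoms: benzyl bromide BrCc1ccccc1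
Why: Double Williamson ether synthesis, to which the aryl iodide and fluoride are inert.

Step 5
Reactants: 7 1,3-bis(benzyloxy)-5-fluoro-2-iodobenzene; 4 (2S)-7-(benzyloxy)-2-[4-(benzyloxy)phenyl]chroman-4-one
Product: 9 (2S)-7-(benzyloxy)-2-[4-(benzyloxy)phenyl]-4-[2,6-bis(benzyloxy)-4-fluorophenyl]chroman-4-ol (both C4u epimers), via arylmagnesium chloride 8 (not isolated)
Conditions: 7, i-PrMgCl·LiCl, THF, -20 °C; then 4 premixed with LaCl3·2LiCl, THF, -20 to 0 °C; aq NH4Cl
Reagents that add atoms: none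
Why: Iodine-magnesium exchange followed by lanthanide-promoted 1,2-addition of the aryl Grignard reagent, in which LaCl3 activates the carbonyl and tempers basicity so that enolisation and ring opening of the flavanone (loss of C2u) should be suppressed; the new C4u carbinol centre may be a mixture because step 6 erases it.

Step 6
Reactants: 9 (2S)-7-(benzyloxy)-2-[4-(benzyloxy)phenyl]-4-[2,6-bis(benzyloxy)-4-fluorophenyl]chroman-4-ol
Product: 10 (2S,4S)-7-(benzyloxy)-2-[4-(benzyloxy)phenyl]-4-[2,6-bis(benzyloxy)-4-fluorophenyl]chroman (2,4-cis)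
Conditions: Et3SiH, CF3CO2H, CH2Cl2, -40 to -10 °C
Reagents that add atoms: none
Why: Ionic hydrogenation (SN1 ionisation, then silane hydride transfer), in which the C4u cation stabilised by O1u and O7u of ring A should take hydride pseudo-axially on the half-chair that keeps ring B equatorial, that is trans to ring B, leaving ring D equatorial and cis to ring B (4S).

Step 7
Reactants: 10 (2S,4S)-7-(benzyloxy)-2-[4-(benzyloxy)phenyl]-4-[2,6-bis(benzyloxy)-4-fluorophenyl]chroman
Product: 13 (2S,4S)-7-(benzyloxy)-2-[4-(benzyloxy)phenyl]-4-[2,6-bis(benzyloxy)-4-fluoro-3-(hydroxymethyl)phenyl]chroman, via aryllithium 11 (not isolated), via aldehyde 12 (not isolated)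
Conditions: LiN(i-Pr)2, THF, -78 °C; DMF, -78 to -20 °C; then MeOH, NaBH4, 0 °C
Reagents that add atoms: N,N-dimethylformamide CN(C)C=O
Why: Directed ortho-metalation, formylation and borohydride reduction, in which the amide base removes the most acidic ring proton (flanked by fluorine and benzyloxy on ring D); the two such positions interchange by rotation about the C4u–C6 bond, so one constitutional isomer and no new stereocentre should result.

Step 8
Reactants: 13 (2S,4S)-7-(benzyloxy)-2-[4-(benzyloxy)phenyl]-4-[2,6-bis(benzyloxy)-4-fluoro-3-(hydroxymethyl)phenyl]chroman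
Product: 14 (2S,4S)-7-(benzyloxy)-2-[4-(benzyloxy)phenyl]-4-[2,6-bis(benzyloxy)-3-(chloromethyl)-4-fluorophenyl]chroman
Conditions: MsCl, Et3N, CH2Cl2, 0 to 25 °C; used without chromatography
Reagents that add atoms: methanesulfonyl chloride CS(=O)(=O)Cl
Why: Mesylation with in situ chloride displacement, the usual course for electron-rich benzylic alcohols, gives the reactive chloride under non-acidic conditions that spare the benzyl ethers and both stereocentres.

Step 9
Reactants: 15 1,3-dithiane; 16 methyl 4-(benzyloxy)benzoate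
Product: 18 [4-(benzyloxy)phenyl](1,3-dithian-2-yl)methanone, via 2-lithio-1,3-dithiane 17 (not isolated)
Conditions: 15 (2.2 equiv), n-BuLi (2.1 equiv), THF, -30 °C; 16, -78 to 0 °C; H2O
Reagents that add atoms: none
Why: Corey–Seebach acylation of 2-lithio-1,3-dithiane by an ester, with over-addition blocked because the second equivalent of 17 removes the acidic C–H of the product.

Step 10
Reactants: 18 [4-(benzyloxy)phenyl](1,3-dithian-2-yl)methanone
Product: 19 (R)-[4-(benzyloxy)phenyl](1,3-dithian-2-yl)methanol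
Conditions: chiral Me-CBS (0.2 equiv) of the sense that gives (R)-19, BH3·SMe2, THF, -20 °C; MeOH
Reagents that add atoms: none
Why: Corey–Bakshi–Shibata reduction of a 2-acyl-1,3-dithiane, in which the ketone binds the oxazaborolidine boron anti to the larger group and borane hydride is delivered to one face, the chosen catalyst enantiomer setting C2 as R.

Step 11
Reactants: 19 (R)-[4-(benzyloxy)phenyl](1,3-dithian-2-yl)methanol; 14 (2S,4S)-7-(benzyloxy)-2-[4-(benzyloxy)phenyl]-4-[2,6-bis(benzyloxy)-3-(chloromethyl)-4-fluorophenyl]chroman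
Product: 22 (2R)-5,7-bis(benzyloxy)-2-[4-(benzyloxy)phenyl]-6-{(2S,4S)-7-(benzyloxy)-2-[4-(benzyloxy)phenyl]chroman-4-yl}spiro[chroman-3,2'-[1,3]dithiane], via dilithiated carbinol 20 (not isolated), via lithium alkoxide 21 (not isolated)
Conditions: 19, n-BuLi (2.1 equiv), THF, -30 °C; 14, -78 to 0 °C; then KOt-Bu, 18-crown-6, DMPU, 60 °C
Reagents that add atoms: none
Why: Proposed new method: the dilithiated carbinol 20 should attack the benzylic chloride of 14 through its far more basic dithiane carbon (SN2, C4–C3 bond), and the alkoxide 21, now three atoms from C8a, should after Li/K exchange in DMPU with 18-crown-6 add to C8a and expel fluoride (SNAr, O1–C8a bond), so that a C3/O1 1,3-dinucleophile and a C4/C8a 1,3-dielectrophile are stitched into ring F in one flask. The closest known reaction types are Corey–Seebach alkylation of 2-substituted 2-lithio-1,3-dithianes including their hydroxyalkyl dianions, pyran closure by intramolecular SNAr of a benzylic alkoxide on a 3,5-dialkoxyfluorobenzene, and the domino C-benzylation/O-arylation of 2-halobenzyl halides by 1,3-dicarbonyl compounds; what is new is their merger with an acyl-anion carbon. Ring F, the only ring closed, forms by 6-endo-trig addition at C8a to a Meisenheimer adduct whose charge rests on C4a, C6 and C8, positions free of oxygen because O5 and O7 are meta to C8a, and the gem-dithio carbon C3 should speed closure (Thorpe–Ingold effect). No stereocentre is created, since C3 is a symmetric spiro dithioketal carbon, and C2 keeps its R configuration because its C–O bond is never broken and its hydrogen is not acidic beside the oxide. The step needs C- over O-benzylation (secured by the basicity gap at -78 °C), six- over five-membered closure (secured because C3 carries sulfur and no second oxide) and closure to the 4u-6 rather than the 4u-8 isomer (secured because ring D holds a single fluorine, para to C6).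

Step 12
Reactants: 22 (2R)-5,7-bis(benzyloxy)-2-[4-(benzyloxy)phenyl]-6-{(2S,4S)-7-(benzyloxy)-2-[4-(benzyloxy)phenyl]chroman-4-yl}spiro[chroman-3,2'-[1,3]dithiane]
Product: 23 (2R)-5,7-bis(benzyloxy)-2-[4-(benzyloxy)phenyl]-6-{(2S,4S)-7-(benzyloxy)-2-[4-(benzyloxy)phenyl]chroman-4-yl}chroman-3-one
Conditions: MeI, CaCO3, MeCN/THF/H2O, 50 °C
Reagents that add atoms: water O
Why: Alkylative hydrolysis of a dithioketal (S-methylation, thionium formation, capture by water), a non-oxidative method that spares the electron-rich rings, with the CaCO3 buffer keeping the medium neutral so that C2, now alpha to the ketone, should not epimerise.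

Step 13
Reactants: 23 (2R)-5,7-bis(benzyloxy)-2-[4-(benzyloxy)phenyl]-6-{(2S,4S)-7-(benzyloxy)-2-[4-(benzyloxy)phenyl]chroman-4-yl}chroman-3-one
Product: 24 (2R,3R)-5,7-bis(benzyloxy)-2-[4-(benzyloxy)phenyl]-6-{(2S,4S)-7-(benzyloxy)-2-[4-(benzyloxy)phenyl]chroman-4-yl}chroman-3-ol
Conditions: Li[HB(s-Bu)3] (L-Selectride), THF, -78 °C; aq NH4Cl
Reagents that add atoms: none
Why: Diastereoselective ketone reduction by a bulky trialkylborohydride, the standard entry to 2,3-cis flavan-3-ols from flavan-3-ones, in which hydride arrives equatorially on the face anti to equatorial ring E and gives the axial 3-hydroxyl cis to ring E (3R).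

Step 14
Reactants: 24 (2R,3R)-5,7-bis(benzyloxy)-2-[4-(benzyloxy)phenyl]-6-{(2S,4S)-7-(benzyloxy)-2-[4-(benzyloxy)phenyl]chroman-4-yl}chroman-3-ol
Product: 25 (2R,3R)-2-(4-hydroxyphenyl)-6-[(2S,4S)-7-hydroxy-2-(4-hydroxyphenyl)chroman-4-yl]chroman-3,5,7-triol (target)
Conditions: H2 (1 atm), Pd(OH)2/C, THF/MeOH, 25 °C
Reagents that add atoms: none
Why: Catalytic hydrogenolysis of the five aryl benzyl ethers, conditions under which the cyclic C2–O and C2u–O bonds and the C4u–C6 bond of benzylated flavan oligomers normally survive and no stereocentre is touched.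

Compound list
1 | 7-hydroxy-4H-chromen-4-one | O=c1ccoc2cc(O)ccc12 | starting material
2 | 7-(benzyloxy)-4H-chromen-4-one | O=c1ccoc2cc(OCc3ccccc3)ccc12 | intermediate
3 | [4-(benzyloxy)phenyl]boronic acid | OB(O)c1ccc(OCc2ccccc2)cc1 | starting material
4 | (2S)-7-(benzyloxy)-2-[4-(benzyloxy)phenyl]chroman-4-one | O(Cc5ccccc5)c1ccc([C@@H]2CC(=O)c3ccc(OCc5ccccc5)cc3O2)cc1 | intermediate
5 | 5-fluorobenzene-1,3-diol | Oc1cc(O)cc(F)c1 | starting material
6 | 5-fluoro-2-iodobenzene-1,3-diol | Oc1cc(F)cc(O)c1I | intermediate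
7 | 1,3-bis(benzyloxy)-5-fluoro-2-iodobenzene | Ic1c(OCc2ccccc2)cc(F)cc1OCc3ccccc3 | intermediate
8 | [2,6-bis(benzyloxy)-4-fluorophenyl]magnesium chloride | Cl[Mg]c1c(OCc2ccccc2)cc(F)cc1OCc3ccccc3 | intermediate
9 | (2S)-7-(benzyloxy)-2-[4-(benzyloxy)phenyl]-4-[2,6-bis(benzyloxy)-4-fluorophenyl]chroman-4-ol (both C4u epimers) | O(Cc5ccccc5)c1ccc([C@@H]2CC(O)(c3c(OCc5ccccc5)cc(F)cc3OCc5ccccc5)c3ccc(OCc5ccccc5)cc3O2)cc1 | intermediate
10 | (2S,4S)-7-(benzyloxy)-2-[4-(benzyloxy)phenyl]-4-[2,6-bis(benzyloxy)-4-fluorophenyl]chroman | O(Cc5ccccc5)c1ccc([C@@H]2C[C@H](c3c(OCc5ccccc5)cc(F)cc3OCc5ccccc5)c3ccc(OCc5ccccc5)cc3O2)cc1 | intermediate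
11 | ring-D aryllithium of 10 (lithium between fluorine and benzyloxy) | O(Cc5ccccc5)c1ccc([C@@H]2C[C@H](c3c(OCc5ccccc5)cc(F)c([Li])c3OCc5ccccc5)c3ccc(OCc5ccccc5)cc3O2)cc1 | intermediate
12 | 2,4-bis(benzyloxy)-6-fluoro-3-{(2S,4S)-7-(benzyloxy)-2-[4-(benzyloxy)phenyl]chroman-4-yl}benzaldehyde | O(Cc5ccccc5)c1ccc([C@@H]2C[C@H](c3c(OCc5ccccc5)cc(F)c(C=O)c3OCc5ccccc5)c3ccc(OCc5ccccc5)cc3O2)cc1 | intermediate
13 | (2S,4S)-7-(benzyloxy)-2-[4-(benzyloxy)phenyl]-4-[2,6-bis(benzyloxy)-4-fluoro-3-(hydroxymethyl)phenyl]chroman | O(Cc5ccccc5)c1ccc([C@@H]2C[C@H](c3c(OCc5ccccc5)cc(F)c(CO)c3OCc5ccccc5)c3ccc(OCc5ccccc5)cc3O2)cc1 | intermediate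
14 | (2S,4S)-7-(benzyloxy)-2-[4-(benzyloxy)phenyl]-4-[2,6-bis(benzyloxy)-3-(chloromethyl)-4-fluorophenyl]chroman | O(Cc5ccccc5)c1ccc([C@@H]2C[C@H](c3c(OCc5ccccc5)cc(F)c(CCl)c3OCc5ccccc5)c3ccc(OCc5ccccc5)cc3O2)cc1 | intermediate
15 | 1,3-dithiane | C1CSCSC1 | starting material
16 | methyl 4-(benzyloxy)benzoate | COC(=O)c1ccc(OCc2ccccc2)cc1 | starting material
17 | 2-lithio-1,3-dithiane | [Li]C1SCCCS1 | intermediate
18 | [4-(benzyloxy)phenyl](1,3-dithian-2-yl)methanone | O=C(c1ccc(OCc2ccccc2)cc1)C1SCCCS1 | intermediate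
19 | (R)-[4-(benzyloxy)phenyl](1,3-dithian-2-yl)methanol | C1(SCCCS1)[C@@H](c2ccc(OCc3ccccc3)cc2)O | intermediate
20 | dilithium salt of 19 (oxide at C2, carbanion at the dithiane C2 position) | [C-]1(SCCCS1)[C@@H](c2ccc(OCc3ccccc3)cc2)[O-].[Li+].[Li+] | intermediate
21 | lithium (R)-alkoxide from C-benzylation of 20 by 14 (C8a–F still in place) | O(Cc5ccccc5)c1ccc([C@@H]2C[C@H](c3c(OCc5ccccc5)cc(F)c(CC6(SCCCS6)[C@@H](c7ccc(OCc5ccccc5)cc7)[O-])c3OCc5ccccc5)c3ccc(OCc5ccccc5)cc3O2)cc1.[Li+] | intermediate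
22 | (2R)-5,7-bis(benzyloxy)-2-[4-(benzyloxy)phenyl]-6-{(2S,4S)-7-(benzyloxy)-2-[4-(benzyloxy)phenyl]chroman-4-yl}spiro[chroman-3,2'-[1,3]dithiane] | O(Cc5ccccc5)c1ccc([C@@H]2C[C@H](c3c(OCc5ccccc5)cc4c(c3OCc5ccccc5)CC6(SCCCS6)[C@@H](c3ccc(OCc5ccccc5)cc3)O4)c3ccc(OCc5ccccc5)cc3O2)cc1 | intermediate
23 | (2R)-5,7-bis(benzyloxy)-2-[4-(benzyloxy)phenyl]-6-{(2S,4S)-7-(benzyloxy)-2-[4-(benzyloxy)phenyl]chroman-4-yl}chroman-3-one | O(Cc5ccccc5)c1ccc([C@@H]2C[C@H](c3c(OCc5ccccc5)cc4c(c3OCc5ccccc5)CC(=O)[C@@H](c3ccc(OCc5ccccc5)cc3)O4)c3ccc(OCc5ccccc5)cc3O2)cc1 | intermediate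
24 | (2R,3R)-5,7-bis(benzyloxy)-2-[4-(benzyloxy)phenyl]-6-{(2S,4S)-7-(benzyloxy)-2-[4-(benzyloxy)phenyl]chroman-4-yl}chroman-3-ol | O(Cc5ccccc5)c1ccc([C@@H]2C[C@H](c3c(OCc5ccccc5)cc4c(c3OCc5ccccc5)C[C@@H](O)[C@@H](c3ccc(OCc5ccccc5)cc3)O4)c3ccc(OCc5ccccc5)cc3O2)cc1 | intermediate
25 | (2R,3R)-2-(4-hydroxyphenyl)-6-[(2S,4S)-7-hydroxy-2-(4-hydroxyphenyl)chroman-4-yl]chroman-3,5,7-triol | Oc1ccc([C@@H]2C[C@H](c3c(O)cc4c(c3O)C[C@@H](O)[C@@H](c3ccc(O)cc3)O4)c3ccc(O)cc3O2)cc1 | target

Total step count: 14. Longest linear sequence: 10 steps (1, 2, 5, 6, 7, 8, 11, 12, 13, 14).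

Steps most likely to fail

Step 11 (bears the new-method label). Several processes could interfere:
- The second deprotonation of 19 may stay incomplete.
- Proton transfer or O-benzylation may compete with C-benzylation.
- The hindered alkoxide may undergo retro-addition (cleavage of the C2–C3 bond) before it closes on C8a.

The fallback uses known chemistry. It sets out from 14 and 18 and comes back at 22, building the two bonds separately and creating C2 in between.
- The sodium enolate of 18 (NaH, DMF, 0 °C) is C-benzylated with 14 to give the quaternary 2-aroyl-2-(arylmethyl)-1,3-dithiane F1.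
- CBS reduction with (S)-Me-CBS and BH3·SMe2, now with a clearly larger quaternary dithianyl flank, gives the R carbinol with C8a–F intact F2.
- KH with 18-crown-6 in DMF at 60 °C closes ring F by intramolecular SNAr to 22.

Step 5. Enolisation of the flavanone followed by retro-oxa-Michael ring opening (loss of C2u), or simple failure of the doubly ortho-substituted aryl nucleophile to add, may intervene. The fallback sets out from 4 and 7 and comes back at 10, replacing carbonyl addition by carbene cross-coupling.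
- Compound 4 is condensed with TsNHNH2 (MeOH, 60 °C) to the flavanone N-tosylhydrazone F3.
- Barluenga coupling with iodide 7 (Pd2(dba)3, XPhos, LiOt-Bu, dioxane, 90 °C) gives the 4-aryl-2H-chromene F4.
- Ionic hydrogenation with Et3SiH and CF3CO2H protonates C3u to the same C4u cation as in step 6 and delivers 10.

Step 10. Enantiofacial discrimination may be poor because both ketone substituents are large. The fallback sets out from 18 and comes back at 19, replacing asymmetric catalysis by covalent resolution.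
- NaBH4 in MeOH gives the racemic carbinol F5.
- Esterification with (S)-2-methoxy-2-phenylacetic acid (DCC, DMAP, CH2Cl2) and separation of the two diastereomers by crystallisation or chromatography gives the (S)-O-methylmandelate of the R carbinol F6.
- LiOH in THF/H2O returns 19.

Further compounds
F1 | step 11 | [4-(benzyloxy)phenyl][2-({2,4-bis(benzyloxy)-6-fluoro-3-[(2S,4S)-7-(benzyloxy)-2-(4-benzyloxyphenyl)chroman-4-yl]phenyl}methyl)-1,3-dithian-2-yl]methanone | O(Cc5ccccc5)c1ccc([C@@H]2C[C@H](c3c(OCc5ccccc5)cc(F)c(CC6(SCCCS6)C(=O)c7ccc(OCc5ccccc5)cc7)c3OCc5ccccc5)c3ccc(OCc5ccccc5)cc3O2)cc1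
F2 | step 11 | (R)-[4-(benzyloxy)phenyl][2-({2,4-bis(benzyloxy)-6-fluoro-3-[(2S,4S)-7-(benzyloxy)-2-(4-benzyloxyphenyl)chroman-4-yl]phenyl}methyl)-1,3-dithian-2-yl]methanol | O(Cc5ccccc5)c1ccc([C@@H]2C[C@H](c3c(OCc5ccccc5)cc(F)c(CC6(SCCCS6)[C@@H](c7ccc(OCc5ccccc5)cc7)O)c3OCc5ccccc5)c3ccc(OCc5ccccc5)cc3O2)cc1
F3 | step 5 | N'-{(2S)-7-(benzyloxy)-2-[4-(benzyloxy)phenyl]chroman-4-ylidene}-4-methylbenzenesulfonohydrazide | O(Cc5ccccc5)c1ccc([C@@H]2CC(=NNS(=O)(=O)c6ccc(C)cc6)c3ccc(OCc5ccccc5)cc3O2)cc1
F4 | step 5 | (2S)-7-(benzyloxy)-2-[4-(benzyloxy)phenyl]-4-[2,6-bis(benzyloxy)-4-fluorophenyl]-2H-chromene | O(Cc5ccccc5)c1ccc([C@@H]2C=C(c3c(OCc5ccccc5)cc(F)cc3OCc5ccccc5)c3ccc(OCc5ccccc5)cc3O2)cc1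
F5 | step 10 | rac-[4-(benzyloxy)phenyl](1,3-dithian-2-yl)methanol | OC(c1ccc(OCc2ccccc2)cc1)C1SCCCS1
F6 | step 10 | (R)-[4-(benzyloxy)phenyl](1,3-dithian-2-yl)methyl (S)-2-methoxy-2-phenylacetate | C1(SCCCS1)[C@@H](c2ccc(OCc3ccccc3)cc2)OC(=O)[C@@H](OC)c4ccccc4
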